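**Retrosynthetic overview**

- Euchrenone a17 is taken back to its ring D chromene by chemoselective diimide reduction of the C3″=C4″ alkene.
- The strategy rests on two five-carbon units that each sit ortho to a phenolic oxygen: the prenyl group on C8 next to C7–OH (ring A), and the dimethylpyran ring D fused through C3′ and O4′ (ring B). Both are Claisen retrons, so one thermal cascade on the O7 1,1-dimethylallyl / O4′ 1,1-dimethylpropargyl bis-ether makes the C8–CH2, C3′–C4″ and O1″–C2″ bonds.
- The bis-ether comes from 7-(1,1-dimethylallyloxy)chromone and a C-silylated 4-(1,1-dimethylpropargyloxy)phenylboronic acid by rhodium-catalysed enantioselective 1,4-addition, which sets C2 (S), followed by buffered C-desilylation.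
- Both ethers are installed before C2 exists: copper-catalysed O-propargylation of 7-hydroxychromone and of 4-bromophenol with 3-chloro-3-methylbut-1-yne; Lindlar reduction on the chromone; silylation and Br/Li–borylation on the arene.
- Ring order: rings A and C are bought as the chromone, ring B is attached at C2, ring D is closed last.

Key step: step 8

Numbering: flavanone numbering (O1, C2–C4, ring A C4a–C8a, ring B C1′–C6′); ring D atoms are O1″ (= O4′), C2″ (CMe2), C3″, C4″ (on C3′).

Assumption: the sense of induction of the chiral diene is not fixed here; the enantiomer of 2,5-diphenylbicyclo[2.2.2]octa-2,5-diene (Ph-bod*) is taken that delivers the aryl group to the Re face of C2 of the chromone, which gives (2S). This is to be verified on the first batch and the antipode used if required.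

**Route**

Step 1
Reactants: 1 7-hydroxy-4H-chromen-4-one; 2 3-chloro-3-methylbut-1-yne
Product: 3 7-[(2-methylbut-3-yn-2-yl)oxy]-4H-chromen-4-one
Conditions: CuCl2·2H2O (cat.), DBU, MeCN, 0 °C
Reagents that add atoms: none
Why: Copper-catalysed O-propargylation of a phenol with a tertiary propargylic chloride (phenoxide capture of a copper allenylidene at the tertiary carbon) is the standard way to aryl 1,1-dimethylpropargyl ethers and at 0 °C should alkylate the acidic 7-OH without opening the pyrone ring.

Step 2
Reactants: 3 7-[(2-methylbut-3-yn-2-yl)oxy]-4H-chromen-4-one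
Product: 4 7-[(2-methylbut-3-en-2-yl)oxy]-4H-chromen-4-one
Conditions: H2 (1 atm), Pd/CaCO3 poisoned with Pb(OAc)2 (Lindlar catalyst), quinoline, EtOAc, rt; work-up below 35 °C
Reagents that add atoms: none
Why: Lindlar semihydrogenation takes a terminal alkyne to the alkene and should leave the conjugated, electron-poor C2=C3 bond of the pyrone alone, provided hydrogen uptake is stopped at one equivalent and the product is kept cool so that the tertiary allyl ether does not rearrange early.

Step 3
Reactants: 5 4-bromophenol; 2 3-chloro-3-methylbut-1-yne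
Product: 6 1-bromo-4-[(2-methylbut-3-yn-2-yl)oxy]benzene
Conditions: CuCl2·2H2O (cat.), DBU, MeCN, 0 °C
Reagents that add atoms: none
Why: The same copper-catalysed phenol O-propargylation applies to 4-bromophenol, whose C–Br bond is inert to the copper catalyst at 0 °C.

Step 4
Reactants: 6 1-bromo-4-[(2-methylbut-3-yn-2-yl)oxy]benzene
Product: 8 [3-(4-bromophenoxy)-3-methylbut-1-yn-1-yl]trimethylsilane, via lithium acetylide 7 (not isolated)
Conditions: LiN(i-Pr)2, THF, −78 °C; Me3SiCl, −78 °C → rt
Reagents that add atoms: chlorotrimethylsilane, C[Si](C)(C)Cl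
Why: Deprotonation of the terminal alkyne by the amide base (which does not exchange with the aryl bromide at −78 °C) and C-silylation of the acetylide mask the acidic C–H for the lithiation and shield the triple bond from the rhodium catalyst.

Step 5
Reactants: 8 [3-(4-bromophenoxy)-3-methylbut-1-yn-1-yl]trimethylsilane
Product: 11 (4-{[2-methyl-4-(trimethylsilyl)but-3-yn-2-yl]oxy}phenyl)boronic acid, via aryllithium 9 (not isolated), via lithium aryltriisopropoxyborate 10 (not isolated)
Conditions: n-BuLi, THF, −78 °C; B(Oi-Pr)3, −78 °C → rt; aq. NH4Cl/dil. HCl (pH about 5), 0 °C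
Reagents that add atoms: triisopropyl borate, CC(C)OB(OC(C)C)OC(C)C; water, O
Why: Bromine–lithium exchange followed by borylation with B(Oi-Pr)3 and mild hydrolysis is the standard arylboronic acid synthesis, and with the alkyne silylated there is no acidic hydrogen to quench the aryllithium.

Step 6
Reactants: 4 7-[(2-methylbut-3-en-2-yl)oxy]-4H-chromen-4-one; 11 (4-{[2-methyl-4-(trimethylsilyl)but-3-yn-2-yl]oxy}phenyl)boronic acid
Product: 12 (S)-7-[(2-methylbut-3-en-2-yl)oxy]-2-(4-{[2-methyl-4-(trimethylsilyl)but-3-yn-2-yl]oxy}phenyl)chroman-4-one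
Conditions: [RhCl(C2H4)2]2 (cat.), Ph-bod* (enantiomer as in the assumption), aq. KOH (0.3 equiv), dioxane/H2O, 40 °C
Reagents that add atoms: none
Why: Rhodium-catalysed asymmetric 1,4-addition of an arylboronic acid to a chromone (Hayashi–Miyaura type): the aryl group passes from boron to monovalent rhodium, the aryl–rhodium species inserts C2=C3 and water protonates the rhodium enolate, while the C2-symmetric chiral diene blocks one enantioface so that aryl delivery to the Re face of C2 sets (S); the unactivated monosubstituted alkene next to a quaternary carbon and the silyl-capped, doubly hindered alkyne should not compete with the enone.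

Step 7
Reactants: 12 (S)-7-[(2-methylbut-3-en-2-yl)oxy]-2-(4-{[2-methyl-4-(trimethylsilyl)but-3-yn-2-yl]oxy}phenyl)chroman-4-one
Product: 13 (S)-7-[(2-methylbut-3-en-2-yl)oxy]-2-{4-[(2-methylbut-3-yn-2-yl)oxy]phenyl}chroman-4-one
Conditions: Bu4NF, AcOH (1:1), THF, 0 °C → rt
Reagents that add atoms: none
Why: Fluoride-induced protodesilylation of the alkynylsilane, buffered with acetic acid so that no base can open ring C by retro-oxa-Michael reaction and erode the C2 configuration.

Step 8
Reactants: 13 (S)-7-[(2-methylbut-3-en-2-yl)oxy]-2-{4-[(2-methylbut-3-yn-2-yl)oxy]phenyl}chroman-4-one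
Product: 19 (S)-2-(2,2-dimethyl-2H-chromen-6-yl)-7-hydroxy-8-(3-methylbut-2-en-1-yl)chroman-4-one, via ring A C8-prenyl dienone 14 (not isolated), via ring A prenylphenol propargyl ether 15 (not isolated), via ring B allenyl dienone 16 (not isolated), via ortho-allenylphenol 17 (not isolated), via ortho-quinone methide 18 (not isolated)
Conditions: o-xylene (degassed), 145 °C, sealed tube, Ar
Reagents that add atoms: none
Why: On ring A the tertiary allyl ether undergoes a chair-like [3,3] aromatic Claisen shift with allyl inversion, so that the O7–C bond is exchanged for the C8–CH2 bond and dienone 14 tautomerizes to prenylphenol 15; on ring B the propargyl Claisen [3,3] shift gives allenyl dienone 16, which enolizes to allenylphenol 17, passes by a 1,5-hydrogen shift from O4′–H to the central allene carbon into the (Z)-ortho-quinone methide 18 and closes ring D. The closest known reactions are the thermal rearrangements of aryl 1,1-dimethylallyl ethers to ortho-prenylphenols and of aryl 1,1-dimethylpropargyl ethers to 2,2-dimethyl-2H-chromenes. Ring D is the only ring closed, a six-membered ring formed by thermal disrotatory oxa-6π electrocyclization of a 1-oxatriene whose central double bond is held cis, which makes the O1″–C2″ bond. No stereocentre is created (the sp3 centres C8 in 14 and C3′ in 16 vanish on tautomerization), and since every event is neutral and unimolecular the C2 (S) centre should be carried through untouched. The selectivity required is migration to C8 and not C6 on ring A, which the substrate should secure through the higher double-bond character of C7–C8 in the 4-acylresorcinol-type ring (the C8 dienone keeps the vinylogous ester O1–C8a=C4a–C4=O intact); the para positions C4a and C1′ are substituted and the two ortho positions of ring B are equivalent. The allyl shift is expected to precede the propargyl shift because the tertiary allyl ether rearranges at the lower temperature.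

Step 9
Reactants: 19 (S)-2-(2,2-dimethyl-2H-chromen-6-yl)-7-hydroxy-8-(3-methylbut-2-en-1-yl)chroman-4-one
Product: 20 euchrenone a17, (S)-2-(2,2-dimethylchroman-6-yl)-7-hydroxy-8-(3-methylbut-2-en-1-yl)chroman-4-one
Conditions: 2-O2NC6H4SO2NHNH2 (NBSH, in portions), Et3N, CH2Cl2, rt
Reagents that add atoms: none
Why: Diimide reduction: HN=NH released from the sulfonylhydrazide transfers two hydrogens in a concerted syn six-centre step whose rate falls steeply with alkene substitution, so the cis-disubstituted styrene-type C3″=C4″ bond should be reduced ahead of the trisubstituted prenyl alkene, and the aryl ketone, the phenol and the benzylic C2–O bond (at risk under catalytic hydrogenation) are not affected.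

**Compound list**

1 | 7-hydroxy-4H-chromen-4-one (7-hydroxychromone) | O=c1ccoc2cc(O)ccc12 | starting material
2 | 3-chloro-3-methylbut-1-yne | CC(C)(Cl)C#C | starting material
3 | 7-[(2-methylbut-3-yn-2-yl)oxy]-4H-chromen-4-one | C#CC(C)(C)Oc1ccc2c(c1)occc2=O | intermediate
4 | 7-[(2-methylbut-3-en-2-yl)oxy]-4H-chromen-4-one | C=CC(C)(C)Oc1ccc2c(c1)occc2=O | intermediate
5 | 4-bromophenol | Oc1ccc(Br)cc1 | starting material
6 | 1-bromo-4-[(2-methylbut-3-yn-2-yl)oxy]benzene | C#CC(C)(C)Oc1ccc(Br)cc1 | intermediate
7 | [3-(4-bromophenoxy)-3-methylbut-1-yn-1-yl]lithium | [Li]C#CC(C)(C)Oc1ccc(Br)cc1 | intermediate (not isolated)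
8 | [3-(4-bromophenoxy)-3-methylbut-1-yn-1-yl]trimethylsilane | C[Si](C)(C)C#CC(C)(C)Oc1ccc(Br)cc1 | intermediate
9 | (4-{[2-methyl-4-(trimethylsilyl)but-3-yn-2-yl]oxy}phenyl)lithium | [Li]c1ccc(OC(C)(C)C#C[Si](C)(C)C)cc1 | intermediate (not isolated)
10 | lithium triisopropoxy(4-{[2-methyl-4-(trimethylsilyl)but-3-yn-2-yl]oxy}phenyl)borate | [Li+].CC(C)O[B-](OC(C)C)(OC(C)C)c1ccc(OC(C)(C)C#C[Si](C)(C)C)cc1 | intermediate (not isolated)
11 | (4-{[2-methyl-4-(trimethylsilyl)but-3-yn-2-yl]oxy}phenyl)boronic acid | C[Si](C)(C)C#CC(C)(C)Oc1ccc(B(O)O)cc1 | intermediate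
12 | (S)-7-[(2-methylbut-3-en-2-yl)oxy]-2-(4-{[2-methyl-4-(trimethylsilyl)but-3-yn-2-yl]oxy}phenyl)chroman-4-one | C=CC(C)(C)Oc1ccc2c(c1)O[C@H](c1ccc(OC(C)(C)C#C[Si](C)(C)C)cc1)CC2=O | intermediate
13 | (S)-7-[(2-methylbut-3-en-2-yl)oxy]-2-{4-[(2-methylbut-3-yn-2-yl)oxy]phenyl}chroman-4-one (key-step precursor) | C=CC(C)(C)Oc1ccc2c(c1)O[C@H](c1ccc(OC(C)(C)C#C)cc1)CC2=O | intermediate
14 | (2S)-8-(3-methylbut-2-en-1-yl)-2-{4-[(2-methylbut-3-yn-2-yl)oxy]phenyl}-2,3-dihydro-4H-chromene-4,7(8H)-dione (ring A dienone, C8 epimers) | CC(C)=CCC1C(=O)C=CC2=C1O[C@H](c1ccc(OC(C)(C)C#C)cc1)CC2=O | intermediate (not isolated)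
15 | (S)-7-hydroxy-8-(3-methylbut-2-en-1-yl)-2-{4-[(2-methylbut-3-yn-2-yl)oxy]phenyl}chroman-4-one | CC(C)=CCc1c(O)ccc2c1O[C@H](c1ccc(OC(C)(C)C#C)cc1)CC2=O | intermediate (not isolated)
16 | (2S)-7-hydroxy-8-(3-methylbut-2-en-1-yl)-2-[3-(3-methylbuta-1,2-dien-1-yl)-4-oxocyclohexa-1,5-dien-1-yl]chroman-4-one (ring B allenyl dienone, C3′ epimers) | CC(C)=CCc1c(O)ccc2c1O[C@H](C1=CC(C=C=C(C)C)C(=O)C=C1)CC2=O | intermediate (not isolated)
17 | (S)-7-hydroxy-2-[4-hydroxy-3-(3-methylbuta-1,2-dien-1-yl)phenyl]-8-(3-methylbut-2-en-1-yl)chroman-4-one | CC(C)=CCc1c(O)ccc2c1O[C@H](c1ccc(O)c(C=C=C(C)C)c1)CC2=O | intermediate (not isolated)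
18 | (S)-7-hydroxy-8-(3-methylbut-2-en-1-yl)-2-[(3Z)-3-(3-methylbut-2-en-1-ylidene)-4-oxocyclohexa-1,5-dien-1-yl]chroman-4-one (ortho-quinone methide) | CC(C)=CCc1c(O)ccc2c1O[C@H](C1=C/C(=C/C=C(C)C)C(=O)C=C1)CC2=O | intermediate (not isolated)
19 | (S)-2-(2,2-dimethyl-2H-chromen-6-yl)-7-hydroxy-8-(3-methylbut-2-en-1-yl)chroman-4-one (key-step product) | CC(C)=CCc1c(O)ccc2c1O[C@H](c1ccc3c(c1)C=CC(C)(C)O3)CC2=O | intermediate
20 | euchrenone a17, (S)-2-(2,2-dimethylchroman-6-yl)-7-hydroxy-8-(3-methylbut-2-en-1-yl)chroman-4-one | CC(C)=CCc1c(O)ccc2c1O[C@H](c1ccc3c(c1)CCC(C)(C)O3)CC2=O | target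

**Count**

Total step count: 9.
Longest linear sequence: 7 steps (5 → 6 → 8 → 11 → 12 → 13 → 19 → 20; steps 3, 4, 5, 6, 7, 8, 9).

**Steps most likely to fail**

Step 8 (tandem Claisen cascade). The ring B cascade needs the higher temperature, and at that temperature three things may go wrong. The tertiary allyl ether on the acidic ring A oxygen may fragment with loss of isoprene. Part of the allyl group may migrate to C6. The C2 configuration may erode through reversible retro-oxa-Michael opening of ring C. The fallback sets out from 13 and closes ring D by π-acid catalysis in place of the pericyclic cascade. Ph3PAuNTf2 (cat., monovalent gold) in CH2Cl2 at rt should effect 6-endo hydroarylation of the aryl propargyl ether at C3′ to give (S)-2-(2,2-dimethyl-2H-chromen-6-yl)-7-[(2-methylbut-3-en-2-yl)oxy]chroman-4-one F1. Only the ring A [3,3] shift then needs heat (toluene, 110 °C), and the sequence comes back to the route at 19. The C6/C8 question would remain, but at a much lower temperature.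

Step 6 (rhodium-catalysed asymmetric 1,4-addition). The aryl–rhodium species may insert into the alkene of the allyl ether and expel the aryloxide. It may also react at the alkyne, or protodeboronation may outrun the slow addition to the chromone. Enantioface discrimination may be poor. The fallback sets out from 2 and builds the flavanone by the chalcone route with resolution:
- 2,4-Dihydroxyacetophenone is alkylated with 2 (CuCl2·2H2O, DBU, MeCN, 0 °C) at the non-chelated 4-OH to give 1-[2-hydroxy-4-(2-methylbut-3-yn-2-yloxy)phenyl]ethanone F2.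
- Lindlar reduction gives 1-[2-hydroxy-4-(2-methylbut-3-en-2-yloxy)phenyl]ethanone F3.
- 4-Hydroxybenzaldehyde and 2 give 4-(2-methylbut-3-yn-2-yloxy)benzaldehyde F4 in the same way.
- Claisen–Schmidt condensation of F3 with F4 (KOH, EtOH, rt) gives (E)-1-[2-hydroxy-4-(2-methylbut-3-en-2-yloxy)phenyl]-3-[4-(2-methylbut-3-yn-2-yloxy)phenyl]prop-2-en-1-one F5.
- Oxa-Michael closure (NaOAc, EtOH, reflux, with recycling of unclosed chalcone) gives racemic 7-[(2-methylbut-3-en-2-yl)oxy]-2-{4-[(2-methylbut-3-yn-2-yl)oxy]phenyl}chroman-4-one F6.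
- Preparative HPLC on a chiral stationary phase (amylose tris(3,5-dimethylphenylcarbamate)) separates the (S)-enantiomer, and the sequence comes back to the route at 13.

Step 9 (diimide reduction). The prenyl alkene may be over-reduced, or the ring D alkene, which sits next to the quaternary C2″, may be reduced too slowly for a clean stop. The fallback sets out from 4 and brings ring D in saturated, so that no reduction is needed; it gives up the ring B cascade. Commercial 6-bromo-2,2-dimethylchroman is converted (n-BuLi, THF, −78 °C; B(Oi-Pr)3; mild aqueous acid) into (2,2-dimethylchroman-6-yl)boronic acid F7. Rhodium-catalysed 1,4-addition of F7 to 4 under the conditions of step 6 gives (S)-2-(2,2-dimethylchroman-6-yl)-7-[(2-methylbut-3-en-2-yl)oxy]chroman-4-one F8. Heating F8 in toluene at 110–120 °C should bring about only the O7 → C8 [3,3] shift, and the sequence comes back to the route at 20.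

**Further compounds**

F1 | step 8 | (S)-2-(2,2-dimethyl-2H-chromen-6-yl)-7-[(2-methylbut-3-en-2-yl)oxy]chroman-4-one | C=CC(C)(C)Oc1ccc2c(c1)O[C@H](c1ccc3c(c1)C=CC(C)(C)O3)CC2=O
F2 | step 6 | 1-[2-hydroxy-4-(2-methylbut-3-yn-2-yloxy)phenyl]ethanone | CC(=O)c1ccc(OC(C)(C)C#C)cc1O
F3 | step 6 | 1-[2-hydroxy-4-(2-methylbut-3-en-2-yloxy)phenyl]ethanone | CC(=O)c1ccc(OC(C)(C)C=C)cc1O
F4 | step 6 | 4-(2-methylbut-3-yn-2-yloxy)benzaldehyde | O=Cc1ccc(OC(C)(C)C#C)cc1
F5 | step 6 | (E)-1-[2-hydroxy-4-(2-methylbut-3-en-2-yloxy)phenyl]-3-[4-(2-methylbut-3-yn-2-yloxy)phenyl]prop-2-en-1-one | C=CC(C)(C)Oc1ccc(C(=O)/C=C/c2ccc(OC(C)(C)C#C)cc2)c(O)c1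
F6 | step 6 | racemic 7-[(2-methylbut-3-en-2-yl)oxy]-2-{4-[(2-methylbut-3-yn-2-yl)oxy]phenyl}chroman-4-one | C=CC(C)(C)Oc1ccc2c(c1)OC(c1ccc(OC(C)(C)C#C)cc1)CC2=O
F7 | step 9 | (2,2-dimethylchroman-6-yl)boronic acid | OB(O)c1ccc2c(c1)CCC(C)(C)O2
F8 | step 9 | (S)-2-(2,2-dimethylchroman-6-yl)-7-[(2-methylbut-3-en-2-yl)oxy]chroman-4-one | C=CC(C)(C)Oc1ccc2c(c1)O[C@H](c1ccc3c(c1)CCC(C)(C)O3)CC2=O
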